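**Retrosynthetic overview**
1. The hydroperoxide is installed last, by a Schenck ene reaction on a homoprenyl side chain.
2. The only ring (cyclohept-2-enone, C1–C2 bond) is closed in the penultimate step by a Ru-catalysed, hydroxyl-directed trans-hydroacylation (aldehyde C–H activation) of an acyclic hydroxy-ynal.
3. The Z-enol ester comes from Ru-catalysed anti-Markovnikov addition of 3-methylbut-2-enoic acid to a terminal alkyne; the C1 aldehyde comes from a CH2NO2 group (Nef).
4. C6–C7, with both stereocentres, is formed by an amine-catalysed syn-Michael addition that joins a β-quaternary aldehyde to a nitroalkene.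
5. The C5 quaternary centre is set by Cu-catalysed asymmetric SN2′ allylic alkylation of an E-allylic chloride (from propargyl alcohol and propargyl bromide by Zr-catalysed carboalumination) with a homoprenyl Grignard reagent.

Labels used below: C1 (ring C=O), C2 (bears CH2OH), C3, C4, C5 (quaternary), C6 and C7 are the ring carbons of the target; C8=C9 is the enol ester double bond.
In step 7 whichever ligand enantiomer gives the 5S centre is used.

**Step 1**
Reactants: 1 prop-2-yn-1-ol
Product: 2 tert-butyldimethyl(prop-2-yn-1-yloxy)silane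
Conditions: TBSCl, imidazole, CH2Cl2, 0 °C to rt
Reagents that add atoms: tert-butyldimethylsilyl chloride CC(C)(C)[Si](C)(C)Cl
Why: Silyl ether protection of the primary alcohol keeps the hydroxyl inert towards the organoaluminium, Grignard and oxidation steps that follow.

**Step 2**
Reactants: 2 tert-butyldimethyl(prop-2-yn-1-yloxy)silane; 3 3-bromoprop-1-yne
Product: 4 tert-butyl(hexa-2,5-diyn-1-yloxy)dimethylsilane
Conditions: CuI (10 mol %), Bu4NI (10 mol %), K2CO3, DMF, rt (2 in excess)
Reagents that add atoms: none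
Why: The copper acetylide of 2 displaces the propargylic bromide (Cu-catalysed alkyne–propargyl halide coupling), the standard entry to skipped diynes.

**Step 3**
Reactants: 4 tert-butyl(hexa-2,5-diyn-1-yloxy)dimethylsilane
Product: 6 (2E)-7-(tert-butyldimethylsilyloxy)-3-methylhept-2-en-5-yn-1-ol, via alkenylalane 5 (not isolated)
Conditions: AlMe3 (2.5 equiv), (C5H5)2ZrCl2 (25 mol %), CH2Cl2, 0 °C to rt; then n-BuLi, THF, −78 °C; (CH2O)n, rt; H2O
Reagents that add atoms: trimethylaluminium C[Al](C)C; formaldehyde (from paraformaldehyde) C=O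
Why: Negishi Zr-catalysed carboalumination adds CH3 and Al syn across the terminal alkyne only (CH3 to the internal carbon), and hydroxymethylation of the alanate with retention fixes the E trisubstituted olefin.

**Step 4**
Reactants: 6 (2E)-7-(tert-butyldimethylsilyloxy)-3-methylhept-2-en-5-yn-1-ol
Product: 8 tert-butyl{[(5E)-7-chloro-5-methylhept-5-en-2-yn-1-yl]oxy}dimethylsilane, via mesylate 7 (not isolated)
Conditions: MsCl, LiCl, 2,4,6-collidine, DMF, 0 °C
Reagents that add atoms: lithium chloride [Li+].[Cl-]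
Why: Collington–Meyers chlorination: chloride displaces the primary allylic mesylate by SN2 without allylic transposition or loss of olefin geometry.

**Step 5**
Reactants: 9 1-cyclopropylethan-1-one
Product: 10 2-cyclopropylpropan-2-ol
Conditions: MeMgBr, Et2O, 0 °C to rt; H2O
Reagents that add atoms: methylmagnesium bromide C[Mg]Br
Why: Plain Grignard 1,2-addition to a methyl ketone.

**Step 6**
Reactants: 10 2-cyclopropylpropan-2-ol
Product: 11 5-bromo-2-methylpent-2-ene
Conditions: 48 % aq. HBr, 0 °C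
Reagents that add atoms: hydrogen bromide Br
Why: Julia cyclopropylcarbinyl-to-homoallyl rearrangement: ionisation of the tertiary carbinol and ring opening by bromide give the trisubstituted homoallylic bromide.

**Step 7**
Reactants: 8 tert-butyl{[(5E)-7-chloro-5-methylhept-5-en-2-yn-1-yl]oxy}dimethylsilane; 11 5-bromo-2-methylpent-2-ene
Product: 13 tert-butyl{[(5S)-5-ethenyl-5,9-dimethyldec-8-en-2-yn-1-yl]oxy}dimethylsilane, via Grignard reagent 12 (not isolated)
Conditions: 11, Mg, THF, rt; then slow addition to 8, Cu(O2CC4H3S) (copper thiophene-2-carboxylate, 3 mol %), N,N-bis(1-phenylethyl) binaphthol phosphoramidite (3.3 mol %, all-like diastereomer, enantiomer chosen for the 5S configuration), CH2Cl2, −78 °C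
Reagents that add atoms: none
Why: Copper-catalysed asymmetric allylic alkylation (SN2′): the chiral alkylcopper adds the homoprenyl group to the γ-carbon anti to chloride, and the fixed E geometry (CH3 versus CH2–alkyne) lets the ligand select the olefin face that gives the 5S quaternary centre.

**Step 8**
Reactants: 13 tert-butyl{[(5S)-5-ethenyl-5,9-dimethyldec-8-en-2-yn-1-yl]oxy}dimethylsilane
Product: 15 (3S)-3-[4-(tert-butyldimethylsilyloxy)but-2-yn-1-yl]-3,7-dimethyloct-6-en-1-ol, via alkylborane 14 (not isolated)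
Conditions: 9-BBN, THF, 0 °C to rt; then NaOH, H2O2, 0 °C
Reagents that add atoms: hydrogen peroxide OO
Why: Anti-Markovnikov hydroboration–oxidation; 9-BBN reacts with the monosubstituted vinyl group far faster than with the trisubstituted alkene or the internal alkyne.

**Step 9**
Reactants: 15 (3S)-3-[4-(tert-butyldimethylsilyloxy)but-2-yn-1-yl]-3,7-dimethyloct-6-en-1-ol
Product: 16 (3S)-3-[4-(tert-butyldimethylsilyloxy)but-2-yn-1-yl]-3,7-dimethyloct-6-enal
Conditions: Dess–Martin periodinane, CH2Cl2, rt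
Reagents that add atoms: none
Why: Dess–Martin oxidation stops at the aldehyde, and the neighbouring quaternary carbon rules out epimerisation.

**Step 10**
Reactants: 17 methyl 3-oxobutanoate
Product: 18 methyl (2-methyl-1,3-dioxolan-2-yl)acetate
Conditions: HOCH2CH2OH, p-TsOH (cat.), toluene, reflux, Dean–Stark
Reagents that add atoms: ethane-1,2-diol OCCO
Why: Acid-catalysed ketalisation protects the ketone, which is far more reactive than the ester carbonyl.

**Step 11**
Reactants: 18 methyl (2-methyl-1,3-dioxolan-2-yl)acetate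
Product: 19 2-(2-methyl-1,3-dioxolan-2-yl)ethan-1-ol
Conditions: LiAlH4, THF, 0 °C; aqueous work-up
Reagents that add atoms: none
Why: Hydride reduction of the ester to the primary alcohol leaves the dioxolane untouched.

**Step 12**
Reactants: 19 2-(2-methyl-1,3-dioxolan-2-yl)ethan-1-ol
Product: 20 (2-methyl-1,3-dioxolan-2-yl)acetaldehyde
Conditions: Dess–Martin periodinane, pyridine, CH2Cl2, 0 °C to rt
Reagents that add atoms: none
Why: Buffered Dess–Martin oxidation gives the β-ketal aldehyde without ketal loss or β-elimination.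

**Step 13**
Reactants: 20 (2-methyl-1,3-dioxolan-2-yl)acetaldehyde; 21 nitromethane
Product: 22 1-(2-methyl-1,3-dioxolan-2-yl)-3-nitropropan-2-ol (racemic)
Conditions: 21 (5 equiv), KOt-Bu (10 mol %), THF/t-BuOH, 0 °C
Reagents that add atoms: none
Why: Henry (nitroaldol) reaction; the new carbinol centre is removed in the next step, so its configuration does not matter.

**Step 14**
Reactants: 22 1-(2-methyl-1,3-dioxolan-2-yl)-3-nitropropan-2-ol
Product: 24 2-methyl-2-[(2E)-3-nitroprop-2-en-1-yl]-1,3-dioxolane, via nitro-alcohol mesylate 23 (not isolated)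
Conditions: MsCl, Et3N, CH2Cl2, −20 to 0 °C
Reagents that add atoms: none
Why: Mesylation followed by E1cB elimination gives the thermodynamically favoured E-nitroalkene.

**Step 15**
Reactants: 16 (3S)-3-[4-(tert-butyldimethylsilyloxy)but-2-yn-1-yl]-3,7-dimethyloct-6-enal; 24 2-methyl-2-[(2E)-3-nitroprop-2-en-1-yl]-1,3-dioxolane
Product: 25 (2S,3R)-2-[(5S)-1-(tert-butyldimethylsilyloxy)-5,9-dimethyldec-8-en-2-yn-5-yl]-3-[(2-methyl-1,3-dioxolan-2-yl)methyl]-4-nitrobutanal
Conditions: (S)-2-[diphenyl(trimethylsilyloxy)methyl]pyrrolidine (20 mol %), 4-nitrophenol (20 mol %), toluene, rt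
Reagents that add atoms: none
Why: Hayashi–Jørgensen enamine Michael addition: the E-enamine of 16, shielded on one face by the diphenyl(silyloxy)methyl group, adds to the nitroalkene through the synclinal transition state, so the S catalyst sets C6 (S) and C7 (R) as the syn pair while C5 is a spectator.

**Step 16**
Reactants: 25 (2S,3R)-2-[(5S)-1-(tert-butyldimethylsilyloxy)-5,9-dimethyldec-8-en-2-yn-5-yl]-3-[(2-methyl-1,3-dioxolan-2-yl)methyl]-4-nitrobutanal
Product: 26 tert-butyldimethyl{[(5S)-5,9-dimethyl-5-{(3S,4R)-4-[(2-methyl-1,3-dioxolan-2-yl)methyl]-5-nitropent-1-yn-3-yl}dec-8-en-2-yn-1-yl]oxy}silane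
Conditions: dimethyl (1-diazo-2-oxopropyl)phosphonate, K2CO3, MeOH, 0 °C to rt
Reagents that add atoms: dimethyl (1-diazo-2-oxopropyl)phosphonate CC(=O)C(=[N+]=[N-])P(=O)(OC)OC
Why: Seyferth–Gilbert homologation in the Ohira–Bestmann form turns the aldehyde into the terminal alkyne under mild carbonate, and C6, flanked by the quaternary carbon, resists epimerisation.

**Step 17**
Reactants: 26 the terminal alkyne from step 16; 27 3-methylbut-2-enoic acid
Product: 28 (1Z,3R,4R)-3-[(5S)-1-(tert-butyldimethylsilyloxy)-5,9-dimethyldec-8-en-2-yn-5-yl]-4-[(2-methyl-1,3-dioxolan-2-yl)methyl]-5-nitropent-1-en-1-yl 3-methylbut-2-enoate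
Conditions: Ru(η3-2-methylallyl)2(Ph2P(CH2)4PPh2) (3 mol %), toluene, 65 °C
Reagents that add atoms: none
Why: Ru-catalysed anti-Markovnikov hydro-oxycarbonylation via a ruthenium vinylidene puts the carboxylate on the terminal carbon and gives the Z-enol ester; the internal alkyne cannot form a vinylidene and is left alone.

**Step 18**
Reactants: 28 the protected Z-enol ester from step 17
Product: 29 (1Z,3R,4R)-3-[(5S)-1-hydroxy-5,9-dimethyldec-8-en-2-yn-5-yl]-4-(nitromethyl)-6-oxohept-1-en-1-yl 3-methylbut-2-enoate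
Conditions: 1 M aq. HCl, THF, 0 °C to rt
Reagents that add atoms: water O
Why: Dilute acid hydrolysis removes the primary silyl ether and the dioxolane together, while the enol ester and the nitro group tolerate these conditions.

**Step 19**
Reactants: 29 the nitro keto alcohol from step 18
Product: 31 (1Z,3S,4R)-4-formyl-3-[(5S)-1-hydroxy-5,9-dimethyldec-8-en-2-yn-5-yl]-6-oxohept-1-en-1-yl 3-methylbut-2-enoate, via potassium nitronate 30 (not isolated)
Conditions: KOt-Bu (1.05 equiv), THF, −78 °C; then aq. TiCl3, NH4OAc buffer (pH 5–6), THF/H2O, 0 °C to rt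
Reagents that add atoms: water O
Why: Reductive Nef reaction: only the most acidic CH2NO2 is deprotonated, trivalent titanium reduces the nitronate to the imine, and this hydrolyses to the aldehyde with no base left to epimerise C7.

**Step 20**
Reactants: 31 the hydroxy-ynal from step 19
Product: 32 (Z)-2-[(1S,2S,7R)-5-(hydroxymethyl)-2-methyl-2-(4-methylpent-3-en-1-yl)-6-oxo-7-(2-oxopropyl)cyclohept-4-en-1-yl]ethenyl 3-methylbut-2-enoate
Conditions: [(C5Me5)RuCl]4 (2.5 mol %), CH2Cl2 (5 mM), rt to 40 °C, argon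
Reagents that add atoms: none
Why: Proposed new method: a hydroxyl-directed intramolecular trans-hydroacylation of an internal alkyne by aldehyde C–H activation, in which the (C5Me5)RuCl unit binds the alkyne while its chloride hydrogen-bonds to the propargylic OH, the aldehyde C–H is cleaved at ruthenium to an acyl hydride, the hydride passes to the distal alkyne carbon C3 to give an η2-vinyl (ruthenacyclopropene) species, and the acyl group then migrates to the OH-proximal carbon C2 on the face opposite to H, so that C1 and C4 end up cis on the new C2=C3 bond as the seven-membered ring requires; the closest known reaction types are the trans-hydrostannation and trans-hydrosilylation of propargylic alcohols with the same ruthenium catalyst and the Rh-catalysed trans-hydroacylation of 4-alkynals to cyclopentenones, and no stereocentre is formed or touched.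

**Step 21**
Reactants: 32 the cycloheptenone from step 20
Product: 33 (Z)-2-[(1S,2S,7R)-2-[(2E)-4-hydroperoxy-4-methylpent-2-en-1-yl]-5-(hydroxymethyl)-2-methyl-6-oxo-7-(2-oxopropyl)cyclohept-4-en-1-yl]ethenyl 3-methylbut-2-enoate
Conditions: O2, tetraphenylporphyrin (cat.), visible light, CH2Cl2, 0 °C; chromatographic separation from the secondary hydroperoxide regioisomer
Reagents that add atoms: dioxygen O=O
Why: Schenck ene reaction: singlet oxygen attacks only the electron-rich trisubstituted alkene, and abstraction of an allylic CH2 hydrogen gives the tertiary hydroperoxide with the E-shifted double bond, the enone, enol ester and enoate alkenes being too electron-poor to react.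

**Compound list**
1 | prop-2-yn-1-ol | C#CCO | starting material
2 | tert-butyldimethyl(prop-2-yn-1-yloxy)silane | C#CCO[Si](C)(C)C(C)(C)C | intermediate
3 | 3-bromoprop-1-yne | C#CCBr | starting material
4 | tert-butyl(hexa-2,5-diyn-1-yloxy)dimethylsilane | C#CCC#CCO[Si](C)(C)C(C)(C)C | intermediate
5 | [(1E)-7-(tert-butyldimethylsilyloxy)-2-methylhept-1-en-5-yn-1-yl]dimethylalane | C[Al](C)/C=C(C)/CC#CCO[Si](C)(C)C(C)(C)C | intermediate
6 | (2E)-7-(tert-butyldimethylsilyloxy)-3-methylhept-2-en-5-yn-1-ol | OC/C=C(C)/CC#CCO[Si](C)(C)C(C)(C)C | intermediate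
7 | (2E)-7-(tert-butyldimethylsilyloxy)-3-methylhept-2-en-5-yn-1-yl methanesulfonate | CS(=O)(=O)OC/C=C(C)/CC#CCO[Si](C)(C)C(C)(C)C | intermediate
8 | tert-butyl{[(5E)-7-chloro-5-methylhept-5-en-2-yn-1-yl]oxy}dimethylsilane | ClC/C=C(C)/CC#CCO[Si](C)(C)C(C)(C)C | intermediate
9 | 1-cyclopropylethan-1-one | CC(=O)C1CC1 | starting material
10 | 2-cyclopropylpropan-2-ol | CC(C)(O)C1CC1 | intermediate
11 | 5-bromo-2-methylpent-2-ene | CC(C)=CCCBr | intermediate
12 | (4-methylpent-3-en-1-yl)magnesium bromide | CC(C)=CCC[Mg]Br | intermediate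
13 | tert-butyl{[(5S)-5-ethenyl-5,9-dimethyldec-8-en-2-yn-1-yl]oxy}dimethylsilane (C5 S) | CC(C)(C)[Si](C)(C)OCC#CC[C@](C)(CCC=C(C)C)C=C | intermediate
14 | 9-[(3S)-3-{4-(tert-butyldimethylsilyloxy)but-2-yn-1-yl}-3,7-dimethyloct-6-en-1-yl]-9-borabicyclo[3.3.1]nonane | CC(C)(C)[Si](C)(C)OCC#CC[C@](C)(CCC=C(C)C)CCB1C2CCCC1CCC2 | intermediate
15 | (3S)-3-[4-(tert-butyldimethylsilyloxy)but-2-yn-1-yl]-3,7-dimethyloct-6-en-1-ol | CC(C)(C)[Si](C)(C)OCC#CC[C@](C)(CCC=C(C)C)CCO | intermediate
16 | (3S)-3-[4-(tert-butyldimethylsilyloxy)but-2-yn-1-yl]-3,7-dimethyloct-6-enal | CC(C)(C)[Si](C)(C)OCC#CC[C@](C)(CCC=C(C)C)CC=O | intermediate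
17 | methyl 3-oxobutanoate | CC(=O)CC(=O)OC | starting material
18 | methyl (2-methyl-1,3-dioxolan-2-yl)acetate | CC1(CC(=O)OC)OCCO1 | intermediate
19 | 2-(2-methyl-1,3-dioxolan-2-yl)ethan-1-ol | CC1(CCO)OCCO1 | intermediate
20 | (2-methyl-1,3-dioxolan-2-yl)acetaldehyde | CC1(CC=O)OCCO1 | intermediate
21 | nitromethane | C[N+](=O)[O-] | starting material
22 | 1-(2-methyl-1,3-dioxolan-2-yl)-3-nitropropan-2-ol (racemic) | CC1(CC(O)C[N+](=O)[O-])OCCO1 | intermediate
23 | 1-(2-methyl-1,3-dioxolan-2-yl)-3-nitropropan-2-yl methanesulfonate | CC1(CC(OS(C)(=O)=O)C[N+](=O)[O-])OCCO1 | intermediate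
24 | 2-methyl-2-[(2E)-3-nitroprop-2-en-1-yl]-1,3-dioxolane | CC1(C/C=C/[N+](=O)[O-])OCCO1 | intermediate
25 | (2S,3R)-2-[(5S)-1-(tert-butyldimethylsilyloxy)-5,9-dimethyldec-8-en-2-yn-5-yl]-3-[(2-methyl-1,3-dioxolan-2-yl)methyl]-4-nitrobutanal (C5 S, C6 S, C7 R) | CC1(OCCO1)C[C@@H](C[N+](=O)[O-])[C@H](C=O)[C@@](C)(CCC=C(C)C)CC#CCO[Si](C)(C)C(C)(C)C | intermediate
26 | tert-butyldimethyl{[(5S)-5,9-dimethyl-5-{(3S,4R)-4-[(2-methyl-1,3-dioxolan-2-yl)methyl]-5-nitropent-1-yn-3-yl}dec-8-en-2-yn-1-yl]oxy}silane | CC1(OCCO1)C[C@@H](C[N+](=O)[O-])[C@H](C#C)[C@@](C)(CCC=C(C)C)CC#CCO[Si](C)(C)C(C)(C)C | intermediate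
27 | 3-methylbut-2-enoic acid | CC(C)=CC(=O)O | starting material
28 | (1Z,3R,4R)-3-[(5S)-1-(tert-butyldimethylsilyloxy)-5,9-dimethyldec-8-en-2-yn-5-yl]-4-[(2-methyl-1,3-dioxolan-2-yl)methyl]-5-nitropent-1-en-1-yl 3-methylbut-2-enoate | CC1(OCCO1)C[C@@H](C[N+](=O)[O-])[C@H](/C=C\OC(=O)C=C(C)C)[C@@](C)(CCC=C(C)C)CC#CCO[Si](C)(C)C(C)(C)C | intermediate
29 | (1Z,3R,4R)-3-[(5S)-1-hydroxy-5,9-dimethyldec-8-en-2-yn-5-yl]-4-(nitromethyl)-6-oxohept-1-en-1-yl 3-methylbut-2-enoate | CC(=O)C[C@@H](C[N+](=O)[O-])[C@H](/C=C\OC(=O)C=C(C)C)[C@@](C)(CCC=C(C)C)CC#CCO | intermediate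
30 | potassium nitronate of 29 | CC(=O)C[C@@H](C=[N+]([O-])[O-])[C@H](/C=C\OC(=O)C=C(C)C)[C@@](C)(CCC=C(C)C)CC#CCO.[K+] | intermediate
31 | (1Z,3S,4R)-4-formyl-3-[(5S)-1-hydroxy-5,9-dimethyldec-8-en-2-yn-5-yl]-6-oxohept-1-en-1-yl 3-methylbut-2-enoate (C5 S, C6 S, C7 R) | CC(=O)C[C@@H](C=O)[C@H](/C=C\OC(=O)C=C(C)C)[C@@](C)(CCC=C(C)C)CC#CCO | intermediate
32 | (Z)-2-[(1S,2S,7R)-5-(hydroxymethyl)-2-methyl-2-(4-methylpent-3-en-1-yl)-6-oxo-7-(2-oxopropyl)cyclohept-4-en-1-yl]ethenyl 3-methylbut-2-enoate | CC(=O)C[C@H]1C(=O)C(CO)=CC[C@](C)(CCC=C(C)C)[C@H]1/C=C\OC(=O)C=C(C)C | intermediate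
33 | (Z)-2-[(1S,2S,7R)-2-[(2E)-4-hydroperoxy-4-methylpent-2-en-1-yl]-5-(hydroxymethyl)-2-methyl-6-oxo-7-(2-oxopropyl)cyclohept-4-en-1-yl]ethenyl 3-methylbut-2-enoate | CC(=O)C[C@H]1C(=O)C(CO)=CC[C@](C)(C/C=C/C(C)(C)OO)[C@H]1/C=C\OC(=O)C=C(C)C | target

**Step count**
Total: 21 steps. Longest linear sequence: 14 steps (1–4, 7–9, 15–21). Steps 5–6 (side-chain bromide) and 10–14 (nitroalkene) run in parallel.

**Steps most likely to fail and their fallbacks**

Step 20 (the new ring closure). The risks are decarbonylation, closure at the other alkyne carbon, or no C–H activation at all. The fallback sets out from 31 and comes back at 32 through known stepwise chemistry. Trans-hydrostannation of 31 with Bu3SnH and [(C5Me5)RuCl]4, which places tin on the OH-proximal carbon, gives the (Z)-2-stannyl allylic alcohol F1. Iododestannylation (I2, CH2Cl2, −78 °C) gives the (Z)-2-iodo allylic alcohol F2. An intramolecular Nozaki–Hiyama–Kishi reaction (CrCl2, NiCl2 cat., DMSO) closes the ring to the cycloheptenediol F3. Selective silylation of the primary hydroxyl (TBSCl, imidazole) gives the monosilyl ether F4. Dess–Martin oxidation gives the silylated enone F5, and HF·pyridine returns 32.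

Step 19 (Nef reaction on a substrate carrying an enol ester, a ketone and an alkyne). The fallback sets out from 28 and comes back at 31, avoiding the nitronate and titanium. Oxidation of the primary nitro group with NaNO2 and AcOH in DMSO gives the protected carboxylic acid F6. Reduction through the mixed anhydride (i-BuOCOCl, N-methylmorpholine; then NaBH4) gives the protected primary alcohol F7. Dess–Martin oxidation gives the protected aldehyde F8, and 1 M aq. HCl in THF removes the silyl ether and the dioxolane to give 31.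

Step 21 (roughly equal amounts of the tertiary and secondary hydroperoxides are expected). The fallback sets out from 32 and comes back at 33 with the regiochemistry fixed by selenium chemistry. Hydroxyselenenylation of the trisubstituted alkene (N-(phenylseleno)phthalimide, H2O, camphorsulfonic acid cat.) gives the β-hydroxy selenide F9, with OH on the tertiary carbon. Oxidation with H2O2 and pyridine and syn-elimination of the selenoxide give the E tertiary allylic alcohol F10. Perhydrolysis (50 % H2O2, H2SO4 cat., Et2O, 0 °C) gives 33.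

**Further compounds**
F1 | step 20 | (Z)-2-tributylstannyl allylic alcohol from 31 (Sn on C2, cis to C4) | CC(=O)C[C@@H](C=O)[C@H](/C=C\OC(=O)C=C(C)C)[C@@](C)(CCC=C(C)C)C/C=C(/CO)[Sn](CCCC)(CCCC)CCCC
F2 | step 20 | (Z)-2-iodo allylic alcohol from 31 (I on C2, cis to C4) | CC(=O)C[C@@H](C=O)[C@H](/C=C\OC(=O)C=C(C)C)[C@@](C)(CCC=C(C)C)C/C=C(/CO)I
F3 | step 20 | cycloheptenediol, the C1 carbinol of 32 (C1 epimers) | CC(=O)C[C@H]1C(O)C(CO)=CC[C@](C)(CCC=C(C)C)[C@H]1/C=C\OC(=O)C=C(C)C
F4 | step 20 | primary tert-butyldimethylsilyl ether of F3 | CC(=O)C[C@H]1C(O)C(CO[Si](C)(C)C(C)(C)C)=CC[C@](C)(CCC=C(C)C)[C@H]1/C=C\OC(=O)C=C(C)C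
F5 | step 20 | tert-butyldimethylsilyl ether of 32 | CC(=O)C[C@H]1C(=O)C(CO[Si](C)(C)C(C)(C)C)=CC[C@](C)(CCC=C(C)C)[C@H]1/C=C\OC(=O)C=C(C)C
F6 | step 19 | C1 carboxylic acid with silyl ether and dioxolane in place | CC1(OCCO1)C[C@@H](C(=O)O)[C@H](/C=C\OC(=O)C=C(C)C)[C@@](C)(CCC=C(C)C)CC#CCO[Si](C)(C)C(C)(C)C
F7 | step 19 | C1 primary alcohol with silyl ether and dioxolane in place | CC1(OCCO1)C[C@@H](CO)[C@H](/C=C\OC(=O)C=C(C)C)[C@@](C)(CCC=C(C)C)CC#CCO[Si](C)(C)C(C)(C)C
F8 | step 19 | silyl ether and dioxolane protected form of 31 | CC1(OCCO1)C[C@@H](C=O)[C@H](/C=C\OC(=O)C=C(C)C)[C@@](C)(CCC=C(C)C)CC#CCO[Si](C)(C)C(C)(C)C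
F9 | step 21 | β-hydroxy selenide of 32 (PhSe on the secondary carbon, OH on CMe2) | CC(=O)C[C@H]1C(=O)C(CO)=CC[C@](C)(CCC([Se]c2ccccc2)C(C)(C)O)[C@H]1/C=C\OC(=O)C=C(C)C
F10 | step 21 | E tertiary allylic alcohol, the hydroxy analogue of 33 | CC(=O)C[C@H]1C(=O)C(CO)=CC[C@](C)(C/C=C/C(C)(C)O)[C@H]1/C=C\OC(=O)C=C(C)C
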